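The molecule is cut at the (E)-trisubstituted C12=C13 alkene (backbone C1–C23 counted from the ethyl end of ring A; ring A = C3–C7, ring B = C15–C19), which lies between the two pyranone halves and next to the free C11 hydroxyl. A single cross-metathesis joins a 1,1-disubstituted allylic alcohol (fragment 1, C1–C12) to a terminal alkene on the C14 branch of ring B (fragment 2, C13–C23), making the alkene and completing the target with both acetates and the C11 alcohol already in place. Both fragments grow from one symmetric pyranone by lateral aldol additions; C10/C11 come from an Evans aldol, C14 from an enantioconvergent nickel vinylation.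

Key step: step 16

Assumption: mixtures are drawn as follows – racemate 18 as its two enantiomers joined by a dot, chloride 22 with C14 undefined; dienolates 12, 17 and 21 are drawn with the (Z)-ethylidene geometry that avoids A(1,3) strain with the ring methyl; the ligand antipode in step 13 is assigned by analogy with simple 1-chloroethylarenes and is exchanged for its mirror image if the sense of induction proves opposite.

Step 1
Reactants: 1 pentan-3-one; 2 propanoic acid (two molecules are built into the product; used in excess)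
Product: 4 2,6-diethyl-3,5-dimethyl-4H-pyran-4-one, via 4,6-dimethylnonane-3,5,7-trione 3 (not isolated)
Conditions: polyphosphoric acid, neat, about 180 °C
Reagents that add atoms: propanoic acid (the second molecule of 2), CCC(=O)O
Why: One-pot γ-pyranone synthesis in which polyphosphoric acid promotes C-acylation of each α-carbon of the ketone by one molecule of propanoic acid and then cyclodehydration of the resulting 1,3,5-triketone, which should give the symmetric pyranone that supplies both ring A and ring B (no stereocentre is formed).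

Step 2
Reactants: 5 (S)-4-benzyl-3-propanoyloxazolidin-2-one; 6 2-methylprop-2-enal (methacrolein)
Product: 8 (S)-4-benzyl-3-[(2S,3S)-3-hydroxy-2,4-dimethylpent-4-enoyl]oxazolidin-2-one, via boron enolate 7 (not isolated)
Conditions: Bu2BOTf, iPr2NEt, CH2Cl2, 0 °C; then 6, −78 → 0 °C; pH 7 buffer, MeOH, H2O2, 0 °C
Reagents that add atoms: none
Why: Evans syn aldol reaction in which the (Z)-boron enolate 7 adds to the aldehyde through a chair-like Zimmerman–Traxler transition state with the benzyl group of the auxiliary blocking one enolate face, so that C10 and C11 should be set together as the (2S,3S) syn pair under auxiliary control.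

Step 3
Reactants: 8 (S)-4-benzyl-3-[(2S,3S)-3-hydroxy-2,4-dimethylpent-4-enoyl]oxazolidin-2-one
Product: 9 (S)-4-benzyl-3-[(2S,3S)-3-(tert-butyldimethylsilyloxy)-2,4-dimethylpent-4-enoyl]oxazolidin-2-one
Conditions: TBSOTf, 2,6-lutidine, CH2Cl2, −78 → 0 °C
Reagents that add atoms: tert-butyldimethylsilyl trifluoromethanesulfonate, CC(C)(C)[Si](C)(C)OS(=O)(=O)C(F)(F)F
Why: Silyl ether formation with a silyl triflate and a hindered pyridine base is standard for β-hydroxy imides and should proceed without retro-aldol cleavage, the TBS group being chosen because it neither chelates lithium nor migrates readily in the aldolate of step 6.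

Step 4
Reactants: 9 (S)-4-benzyl-3-[(2S,3S)-3-(tert-butyldimethylsilyloxy)-2,4-dimethylpent-4-enoyl]oxazolidin-2-one
Product: 10 (2R,3S)-3-(tert-butyldimethylsilyloxy)-2,4-dimethylpent-4-en-1-ol
Conditions: LiBH4, MeOH (1 equiv), THF, 0 °C
Reagents that add atoms: none
Why: Reductive cleavage of the N-acyl oxazolidinone with LiBH4 is the standard release of Evans adducts as primary alcohols and should leave the silyl ether, the alkene and the C10 stereocentre untouched.

Step 5
Reactants: 10 (2R,3S)-3-(tert-butyldimethylsilyloxy)-2,4-dimethylpent-4-en-1-ol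
Product: 11 (2S,3S)-3-(tert-butyldimethylsilyloxy)-2,4-dimethylpent-4-enal
Conditions: Dess–Martin periodinane, CH2Cl2, 0 °C → rt; used at once
Reagents that add atoms: none
Why: Dess–Martin oxidation converts the primary alcohol into the aldehyde under neutral, non-enolising conditions, so the α-stereocentre C10 should be retained when the aldehyde is used directly.

Step 6
Reactants: 4 2,6-diethyl-3,5-dimethyl-4H-pyran-4-one; 11 (2S,3S)-3-(tert-butyldimethylsilyloxy)-2,4-dimethylpent-4-enal
Product: 13 2-[(2R,3R,4R,5S)-5-(tert-butyldimethylsilyloxy)-3-hydroxy-4,6-dimethylhept-6-en-2-yl]-6-ethyl-3,5-dimethyl-4H-pyran-4-one, via dienolate 12 (not isolated)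
Conditions: 4 (1.5 equiv), LiN(SiMe3)2, THF, −78 °C; then 11, −78 °C; AcOH quench at −78 °C
Reagents that add atoms: none
Why: Lateral (vinylogous) aldol addition of a γ-pyranone dienolate whose lithium sits on the remote C5 oxygen, so that an open transition state with the aldehyde chain anti to the ring should give the 8,9-anti relationship while Felkin–Anh attack on the α-methyl aldehyde (favoured for a bulky nucleophile and a non-chelating silyl ether) sets 9,10-syn, together defining (8R,9R); minor diastereomers are removed by chromatography.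

Step 7
Reactants: 13 2-[(2R,3R,4R,5S)-5-(tert-butyldimethylsilyloxy)-3-hydroxy-4,6-dimethylhept-6-en-2-yl]-6-ethyl-3,5-dimethyl-4H-pyran-4-one
Product: 14 (2R,3R,4R,5S)-5-(tert-butyldimethylsilyloxy)-2-(6-ethyl-3,5-dimethyl-4-oxo-4H-pyran-2-yl)-4,6-dimethylhept-6-en-3-yl acetate
Conditions: Ac2O, pyridine, DMAP (cat.), CH2Cl2, 0 °C → rt
Reagents that add atoms: acetic anhydride, CC(=O)OC(C)=O
Why: Nucleophile-catalysed acylation of the only free hydroxyl places the acetate on O9 while O11 is still masked, so the two oxygens never have to be told apart later.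

Step 8
Reactants: 14 (2R,3R,4R,5S)-5-(tert-butyldimethylsilyloxy)-2-(6-ethyl-3,5-dimethyl-4-oxo-4H-pyran-2-yl)-4,6-dimethylhept-6-en-3-yl acetate
Product: 15 (2R,3R,4S,5S)-2-(6-ethyl-3,5-dimethyl-4-oxo-4H-pyran-2-yl)-5-hydroxy-4,6-dimethylhept-6-en-3-yl acetate (fragment 1)
Conditions: HF·pyridine, pyridine, THF, 0 °C → rt
Reagents that add atoms: none
Why: Fluoride-mediated cleavage of the silyl ether with buffered HF·pyridine is non-basic, so the C11 allylic alcohol should be released without 1,3-migration of the acetyl group from O9 and without touching the pyranone.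

Step 9
Reactants: 4 2,6-diethyl-3,5-dimethyl-4H-pyran-4-one; 16 propanal
Product: 18 racemic anti-2-ethyl-6-(3-hydroxypentan-2-yl)-3,5-dimethyl-4H-pyran-4-one [(2S*,3S*) side chain], via sodium dienolate 17 (not isolated)
Conditions: NaN(SiMe3)2, THF, −78 °C; then propanal (2 equiv), −78 °C; AcOH quench at −78 °C; chromatography
Reagents that add atoms: none
Why: Lateral aldol addition of the sodium dienolate 17, whose loosely bound counter-ion on the remote C17 oxygen cannot organise a closed transition state and whose high reactivity should outpace enolisation of propanal, is expected to favour the anti adduct through an open transition state and so set the C20/C21 relative configuration (racemic, because neither partner is chiral), the syn isomer being separated by chromatography.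

Step 10
Reactants: 18 racemic anti-2-ethyl-6-(3-hydroxypentan-2-yl)-3,5-dimethyl-4H-pyran-4-one
Product: 19 2-ethyl-6-[(2S,3S)-3-hydroxypentan-2-yl]-3,5-dimethyl-4H-pyran-4-one (recovered, unreacted enantiomer)
Conditions: Candida antarctica lipase B (immobilised), vinyl acetate, MTBE, 40 °C, run to just over half conversion; chromatography
Reagents that add atoms: none
Why: Lipase-catalysed kinetic resolution by irreversible transacetylation, in which the empirical size model for secondary alcohols (ethyl as the medium group, the branched pyranonyl-ethyl group as the large one) predicts acetylation of the (21R) enantiomer, so that driving the conversion just past one half should leave the wanted (20S,21S) alcohol in high enantiomeric purity.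

Step 11
Reactants: 19 2-ethyl-6-[(2S,3S)-3-hydroxypentan-2-yl]-3,5-dimethyl-4H-pyran-4-one
Product: 20 2-ethyl-3,5-dimethyl-6-[(2S,3S)-3-(triethylsilyloxy)pentan-2-yl]-4H-pyran-4-one
Conditions: TESCl, imidazole, DMF, 0 °C → rt
Reagents that add atoms: chlorotriethylsilane, CC[Si](Cl)(CC)CC
Why: Standard silylation removes the acidic hydroxyl so that the next step needs a single equivalent of base and no lithium alkoxide prone to retro-aldol cleavage is present.

Step 12
Reactants: 20 2-ethyl-3,5-dimethyl-6-[(2S,3S)-3-(triethylsilyloxy)pentan-2-yl]-4H-pyran-4-one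
Product: 22 2-(1-chloroethyl)-3,5-dimethyl-6-[(2S,3S)-3-(triethylsilyloxy)pentan-2-yl]-4H-pyran-4-one (both C14 epimers), via dienolate 21 (not isolated)
Conditions: LiN(SiMe3)2, THF, −78 °C; then cannulated into C2Cl6, THF, −78 °C
Reagents that add atoms: hexachloroethane, ClC(Cl)(Cl)C(Cl)(Cl)Cl
Why: Kinetic lateral deprotonation should occur at the unhindered C14 methylene and not at the tertiary C20–H, and halophilic attack of the dienolate on hexachloroethane (electrophilic chlorination of a stabilised carbanion) should give the secondary chloride, whose C14 epimer mixture is of no consequence because the next step is stereoconvergent.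

Step 13
Reactants: 22 2-(1-chloroethyl)-3,5-dimethyl-6-[(2S,3S)-3-(triethylsilyloxy)pentan-2-yl]-4H-pyran-4-one; 23 bromoethene (vinyl bromide, 1 M in THF)
Product: 24 2-[(2R)-but-3-en-2-yl]-3,5-dimethyl-6-[(2S,3S)-3-(triethylsilyloxy)pentan-2-yl]-4H-pyran-4-one
Conditions: NiCl2(dme) (10 mol %), (3aS,3a′S,8aR,8a′R)-2,2′-(cyclopropane-1,1-diyl)bis(3a,8a-dihydro-8H-indeno[1,2-d]oxazole) (11 mol %), Mn powder, NaI, DMA, 0 °C
Reagents that add atoms: none
Why: Nickel-catalysed enantioconvergent reductive cross-coupling of a secondary benzylic-type chloride with a vinyl bromide, in which halogen abstraction by low-valent nickel turns both C14 epimers into the same planar pyranone-stabilised radical that is captured by the chiral bis(oxazoline)–nickel vinyl species, so that reductive elimination should set C14 as R under ligand control while C20 and C21 are spectators.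

Step 14
Reactants: 24 2-[(2R)-but-3-en-2-yl]-3,5-dimethyl-6-[(2S,3S)-3-(triethylsilyloxy)pentan-2-yl]-4H-pyran-4-one
Product: 25 2-[(2R)-but-3-en-2-yl]-6-[(2S,3S)-3-hydroxypentan-2-yl]-3,5-dimethyl-4H-pyran-4-one
Conditions: HF·pyridine, pyridine, THF, 0 °C
Reagents that add atoms: none
Why: Desilylation with HF·pyridine is non-basic, so the triethylsilyl ether should be cleaved without epimerising the doubly activated C14–H or moving the terminal alkene into conjugation with ring B.

Step 15
Reactants: 25 2-[(2R)-but-3-en-2-yl]-6-[(2S,3S)-3-hydroxypentan-2-yl]-3,5-dimethyl-4H-pyran-4-one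
Product: 26 (2S,3S)-2-{6-[(2R)-but-3-en-2-yl]-3,5-dimethyl-4-oxo-4H-pyran-2-yl}pentan-3-yl acetate (fragment 2)
Conditions: Ac2O, pyridine, DMAP (cat.), CH2Cl2, 0 °C → rt
Reagents that add atoms: acetic anhydride, CC(=O)OC(C)=O
Why: DMAP-catalysed acetylation under weakly basic conditions should esterify O21 and complete fragment 2 without affecting C14.

Step 16
Reactants: 15 fragment 1; 26 fragment 2 (2 equiv)
Product: 27 the target (8R,9R,10S,11S,12E,14R,20S,21S in backbone numbering)
Conditions: second-generation Hoveyda–Grubbs catalyst [RuCl2(H2IMes)(=CH-C6H4-2-OiPr)] (2 × 10 mol %), 1,4-benzoquinone (20 mol %), toluene, 70 °C, argon sparge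
Reagents that add atoms: none
Why: The reaction is an olefin cross-metathesis by the carbene/metallacycle (Chauvin) mechanism: the ruthenium carbene first exchanges onto the monosubstituted alkene of 26, this alkylidene adds across the 1,1-disubstituted alkene of 15 to a ruthenacyclobutane, and its opening delivers the C12=C13 bond while the methylidene left on ruthenium is returned to the cycle with loss of ethene. The closest known reaction type is the cross-metathesis of methallyl-type 1,1-disubstituted allylic alcohols with terminal alkenes to trisubstituted alkenes, used here with allylic branching on both partners. No ring is closed and no stereocentre is created; the only new stereo-element is the alkene geometry, which should be E because metathesis is reversible and the isomer with the C11 and C14 branches trans is the more stable one. Cross-selectivity is needed and is secured by the substrates: 15 cannot dimerise (that would need a tetrasubstituted alkene), the C14 branch slows dimerisation of 26 and any dimer formed re-enters the cycle, and the unprotected C11 hydroxyl exploits the known accelerating effect of an allylic OH on metathesis at its own alkene. 1,4-Benzoquinone intercepts ruthenium hydrides that would otherwise move the new or the terminal alkene into conjugation with ring B and erode C14. Both acetates and the C11 alcohol are already in their final state, so the product is the target.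

Compound list
1 | pentan-3-one | CCC(=O)CC | starting material
2 | propanoic acid | CCC(=O)O | starting material
3 | 4,6-dimethylnonane-3,5,7-trione (not isolated) | CCC(=O)C(C)C(=O)C(C)C(=O)CC | intermediate
4 | 2,6-diethyl-3,5-dimethyl-4H-pyran-4-one | CCc1oc(CC)c(C)c(=O)c1C | intermediate
5 | (S)-4-benzyl-3-propanoyloxazolidin-2-one | O=C1OC[C@H](Cc2ccccc2)N1C(=O)CC | starting material
6 | 2-methylprop-2-enal (methacrolein) | CC(=C)C=O | starting material
7 | (S)-4-benzyl-3-[(Z)-1-(dibutylboranyloxy)prop-1-en-1-yl]oxazolidin-2-one (not isolated) | O=C1OC[C@H](Cc2ccccc2)N1/C(OB(CCCC)CCCC)=C/C | intermediate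
8 | (S)-4-benzyl-3-[(2S,3S)-3-hydroxy-2,4-dimethylpent-4-enoyl]oxazolidin-2-one | O=C1OC[C@H](Cc2ccccc2)N1C(=O)[C@@H](C)[C@H](O)C(C)=C | intermediate
9 | (S)-4-benzyl-3-[(2S,3S)-3-(tert-butyldimethylsilyloxy)-2,4-dimethylpent-4-enoyl]oxazolidin-2-one | O=C1OC[C@H](Cc2ccccc2)N1C(=O)[C@@H](C)[C@H](O[Si](C)(C)C(C)(C)C)C(C)=C | intermediate
10 | (2R,3S)-3-(tert-butyldimethylsilyloxy)-2,4-dimethylpent-4-en-1-ol | OC[C@@H](C)[C@H](O[Si](C)(C)C(C)(C)C)C(C)=C | intermediate
11 | (2S,3S)-3-(tert-butyldimethylsilyloxy)-2,4-dimethylpent-4-enal | O=C[C@@H](C)[C@H](O[Si](C)(C)C(C)(C)C)C(C)=C | intermediate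
12 | lithium (6Z)-2-ethyl-6-ethylidene-3,5-dimethyl-6H-pyran-4-olate (lateral lithium dienolate of 4, not isolated) | C/C=C1\OC(CC)=C(C)C(O[Li])=C1C | intermediate
13 | 2-[(2R,3R,4R,5S)-5-(tert-butyldimethylsilyloxy)-3-hydroxy-4,6-dimethylhept-6-en-2-yl]-6-ethyl-3,5-dimethyl-4H-pyran-4-one | CCc1oc([C@H](C)[C@H](O)[C@@H](C)[C@H](O[Si](C)(C)C(C)(C)C)C(C)=C)c(C)c(=O)c1C | intermediate
14 | (2R,3R,4R,5S)-5-(tert-butyldimethylsilyloxy)-2-(6-ethyl-3,5-dimethyl-4-oxo-4H-pyran-2-yl)-4,6-dimethylhept-6-en-3-yl acetate | CCc1oc([C@H](C)[C@H](OC(C)=O)[C@@H](C)[C@H](O[Si](C)(C)C(C)(C)C)C(C)=C)c(C)c(=O)c1C | intermediate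
15 | fragment 1, (2R,3R,4S,5S)-2-(6-ethyl-3,5-dimethyl-4-oxo-4H-pyran-2-yl)-5-hydroxy-4,6-dimethylhept-6-en-3-yl acetate | CCc1oc([C@H](C)[C@H](OC(C)=O)[C@@H](C)[C@H](O)C(C)=C)c(C)c(=O)c1C | intermediate
16 | propanal | CCC=O | starting material
17 | sodium (6Z)-2-ethyl-6-ethylidene-3,5-dimethyl-6H-pyran-4-olate (lateral sodium dienolate of 4, not isolated) | C/C=C1\OC(CC)=C(C)C(O[Na])=C1C | intermediate
18 | racemic anti-2-ethyl-6-(3-hydroxypentan-2-yl)-3,5-dimethyl-4H-pyran-4-one, (2S*,3S*) side chain | CCc1oc([C@@H](C)[C@H](CC)O)c(C)c(=O)c1C.CCc1oc([C@H](C)[C@@H](CC)O)c(C)c(=O)c1C | intermediate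
19 | 2-ethyl-6-[(2S,3S)-3-hydroxypentan-2-yl]-3,5-dimethyl-4H-pyran-4-one | CCc1oc([C@@H](C)[C@H](CC)O)c(C)c(=O)c1C | intermediate
20 | 2-ethyl-3,5-dimethyl-6-[(2S,3S)-3-(triethylsilyloxy)pentan-2-yl]-4H-pyran-4-one | CCc1oc([C@@H](C)[C@H](CC)O[Si](CC)(CC)CC)c(C)c(=O)c1C | intermediate
21 | lithium (6Z)-6-ethylidene-3,5-dimethyl-2-[(2S,3S)-3-(triethylsilyloxy)pentan-2-yl]-6H-pyran-4-olate (lateral dienolate of 20, not isolated) | C/C=C1\OC([C@@H](C)[C@H](CC)O[Si](CC)(CC)CC)=C(C)C(O[Li])=C1C | intermediate
22 | 2-(1-chloroethyl)-3,5-dimethyl-6-[(2S,3S)-3-(triethylsilyloxy)pentan-2-yl]-4H-pyran-4-one, both C14 epimers | CC(Cl)c1oc([C@@H](C)[C@H](CC)O[Si](CC)(CC)CC)c(C)c(=O)c1C | intermediate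
23 | bromoethene (vinyl bromide) | C=CBr | starting material
24 | 2-[(2R)-but-3-en-2-yl]-3,5-dimethyl-6-[(2S,3S)-3-(triethylsilyloxy)pentan-2-yl]-4H-pyran-4-one | C=C[C@@H](C)c1oc([C@@H](C)[C@H](CC)O[Si](CC)(CC)CC)c(C)c(=O)c1C | intermediate
25 | 2-[(2R)-but-3-en-2-yl]-6-[(2S,3S)-3-hydroxypentan-2-yl]-3,5-dimethyl-4H-pyran-4-one | C=C[C@@H](C)c1oc([C@@H](C)[C@H](CC)O)c(C)c(=O)c1C | intermediate
26 | fragment 2, (2S,3S)-2-{6-[(2R)-but-3-en-2-yl]-3,5-dimethyl-4-oxo-4H-pyran-2-yl}pentan-3-yl acetate | C=C[C@@H](C)c1oc([C@@H](C)[C@H](CC)OC(C)=O)c(C)c(=O)c1C | intermediate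
27 | (2R,3R,4S,5S,6E,8R)-8-{6-[(2S,3S)-3-acetoxypentan-2-yl]-3,5-dimethyl-4-oxo-4H-pyran-2-yl}-2-(6-ethyl-3,5-dimethyl-4-oxo-4H-pyran-2-yl)-5-hydroxy-4,6-dimethylnon-6-en-3-yl acetate | CCc1oc([C@H](C)[C@H](OC(C)=O)[C@@H](C)[C@H](O)/C(C)=C/[C@@H](C)c2oc([C@@H](C)[C@H](CC)OC(C)=O)c(C)c(=O)c2C)c(C)c(=O)c1C | target

Total step count: 16.
Longest linear sequence: 9 steps (1, then 9–15 to fragment 2, then 16). The fragment 1 branch is 8 steps (2–8, then 16).

Steps most likely to fail

Step 16. Productive metathesis between two alkenes that are both branched at the allylic carbon may be slower than catalyst decomposition, so that conversion stalls, or hydride-mediated double-bond migration may erode C14. The fallback makes C12=C13 first with a small partner and then builds the ring A half onto it. Setting out from 26, cross-metathesis with an excess of methacrolein 6 (second-generation Hoveyda–Grubbs catalyst, CH2Cl2, 40 °C) should give the (E)-enal F1. Evans syn aldol addition of boron enolate 7 (from 5) gives imide F2, and silylation (TBSOTf, 2,6-lutidine) gives silyl ether F3. NaBH4 in THF/H2O, which spares pyranone and acetate, removes the auxiliary to give alcohol F4, and Dess–Martin oxidation gives aldehyde F5. Addition of F5 to dienolate 12 (from 4) at −78 °C gives the anti, Felkin aldol adduct F6, acetylation gives the O9 acetate F7, and HF·pyridine removes the silyl group to rejoin the route at 27.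

Step 13. Capture of the hindered C14 radical (flanked by the C16 methyl group) by nickel may be slow or poorly face-selective, or the chloride may be lost to homocoupling and β-hydride elimination. The fallback sets C14 by adding hydrogen and a vinyl group across an alkene instead of by substitution. Setting out from 22, dehydrochlorination with DBU (CH2Cl2, rt) gives the 2-ethenylpyranone F8. Nickel-catalysed asymmetric hydrovinylation with ethene ([Ni(η3-C3H5)Br]2, chiral phosphoramidite ligand, NaB[3,5-(CF3)2C6H3]4, CH2Cl2, −78 °C), a known reaction of vinylarenes that gives 3-arylbut-1-enes, then rejoins the route at 24.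

Step 6. Facial selectivity may be poor, because 1,3-induction from the C11 silyloxy stereocentre opposes Felkin attack and the open transition state may tell anti from syn only weakly, giving a mixture at C8/C9. The fallback takes the β-stereocentre out of the aldehyde and creates C11 last. Methyl (S)-3-hydroxy-2-methylpropanoate (purchased) is silylated (TBSCl, imidazole) to ester F9 and reduced (iBu2AlH, CH2Cl2, −78 °C) to aldehyde F10. Setting out from 4, dienolate 12 adds to F10 to give the anti, Felkin aldol adduct F11; acetylation gives acetate F12, HF·pyridine gives primary alcohol F13, and Dess–Martin oxidation gives aldehyde F14. NiCl2-catalysed, CrCl2-mediated addition of 2-bromopropene (Nozaki–Hiyama–Kishi reaction, DMSO/DMF, rt; Felkin addition sets C11) rejoins the route at 15.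

Further compounds
F1 | step 16 | (2S,3S)-2-{3,5-dimethyl-6-[(2R,3E)-4-methyl-5-oxopent-3-en-2-yl]-4-oxo-4H-pyran-2-yl}pentan-3-yl acetate | O=C/C(C)=C/[C@@H](C)c1oc([C@@H](C)[C@H](CC)OC(C)=O)c(C)c(=O)c1C
F2 | step 16 | Evans aldol adduct of F1: (4S)-4-benzyl-3-acyloxazolidin-2-one whose acyl chain is C9–C23 of the backbone with ring B, 11-hydroxy, 21-acetoxy, (10S,11S,12E,14R,20S,21S) | O=C1OC[C@H](Cc2ccccc2)N1C(=O)[C@@H](C)[C@H](O)/C(C)=C/[C@@H](C)c3oc([C@@H](C)[C@H](CC)OC(C)=O)c(C)c(=O)c3C
F3 | step 16 | 11-O-tert-butyldimethylsilyl ether of F2, (10S,11S,12E,14R,20S,21S) | O=C1OC[C@H](Cc2ccccc2)N1C(=O)[C@@H](C)[C@H](O[Si](C)(C)C(C)(C)C)/C(C)=C/[C@@H](C)c3oc([C@@H](C)[C@H](CC)OC(C)=O)c(C)c(=O)c3C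
F4 | step 16 | C9–C23 primary alcohol (9-hydroxy, 11-silyloxy, 21-acetoxy), (10R,11S,12E,14R,20S,21S) | OC[C@@H](C)[C@H](O[Si](C)(C)C(C)(C)C)/C(C)=C/[C@@H](C)c1oc([C@@H](C)[C@H](CC)OC(C)=O)c(C)c(=O)c1C
F5 | step 16 | C9–C23 aldehyde (9-oxo, 11-silyloxy, 21-acetoxy), (10S,11S,12E,14R,20S,21S) | O=C[C@@H](C)[C@H](O[Si](C)(C)C(C)(C)C)/C(C)=C/[C@@H](C)c1oc([C@@H](C)[C@H](CC)OC(C)=O)c(C)c(=O)c1C
F6 | step 16 | 9-O-deacetyl-11-O-tert-butyldimethylsilyl derivative of the target, (8R,9R,10R,11S,12E,14R,20S,21S) | CCc1oc([C@H](C)[C@H](O)[C@@H](C)[C@H](O[Si](C)(C)C(C)(C)C)/C(C)=C/[C@@H](C)c2oc([C@@H](C)[C@H](CC)OC(C)=O)c(C)c(=O)c2C)c(C)c(=O)c1C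
F7 | step 16 | 11-O-tert-butyldimethylsilyl ether of the target, (8R,9R,10R,11S,12E,14R,20S,21S) | CCc1oc([C@H](C)[C@H](OC(C)=O)[C@@H](C)[C@H](O[Si](C)(C)C(C)(C)C)/C(C)=C/[C@@H](C)c2oc([C@@H](C)[C@H](CC)OC(C)=O)c(C)c(=O)c2C)c(C)c(=O)c1C
F8 | step 13 | 2-ethenyl-3,5-dimethyl-6-[(2S,3S)-3-(triethylsilyloxy)pentan-2-yl]-4H-pyran-4-one | C=Cc1oc([C@@H](C)[C@H](CC)O[Si](CC)(CC)CC)c(C)c(=O)c1C
F9 | step 6 | methyl (S)-3-(tert-butyldimethylsilyloxy)-2-methylpropanoate | COC(=O)[C@@H](C)CO[Si](C)(C)C(C)(C)C
F10 | step 6 | (S)-3-(tert-butyldimethylsilyloxy)-2-methylpropanal | O=C[C@@H](C)CO[Si](C)(C)C(C)(C)C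
F11 | step 6 | 2-[(2R,3R,4S)-5-(tert-butyldimethylsilyloxy)-3-hydroxy-4-methylpentan-2-yl]-6-ethyl-3,5-dimethyl-4H-pyran-4-one | CCc1oc([C@H](C)[C@H](O)[C@@H](C)CO[Si](C)(C)C(C)(C)C)c(C)c(=O)c1C
F12 | step 6 | (2R,3R,4S)-5-(tert-butyldimethylsilyloxy)-2-(6-ethyl-3,5-dimethyl-4-oxo-4H-pyran-2-yl)-4-methylpentan-3-yl acetate | CCc1oc([C@H](C)[C@H](OC(C)=O)[C@@H](C)CO[Si](C)(C)C(C)(C)C)c(C)c(=O)c1C
F13 | step 6 | (2R,3R,4S)-2-(6-ethyl-3,5-dimethyl-4-oxo-4H-pyran-2-yl)-5-hydroxy-4-methylpentan-3-yl acetate | CCc1oc([C@H](C)[C@H](OC(C)=O)[C@@H](C)CO)c(C)c(=O)c1C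
F14 | step 6 | (2R,3S,4R)-2-(6-ethyl-3,5-dimethyl-4-oxo-4H-pyran-2-yl)-4-methyl-5-oxopentan-3-yl acetate | CCc1oc([C@H](C)[C@H](OC(C)=O)[C@@H](C)C=O)c(C)c(=O)c1C
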